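The bond between C6 of the indenone benzo ring and its guaiazulenyl group is the one to cut. In that ring C6 sits between the C7 methyl and C5–H, meta to C4, while C4 and C7 are para. A C4 phenol can therefore be oxidised to a C7 p-quinol in which C6 is the only hydrogen-bearing β-carbon of the dienone. In one operation guaiazulene adds there through C3–H and water is lost from C7, which forges the hindered aryl–azulene bond and returns the C4 phenol as the handle for the carbinol. The precursor is the bicyclic quinol 7-hydroxy-3,7-dimethyl-2,3-dihydroindene-1,4-dione, made in three steps from 4,6-dimethylcoumarin.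

Key step: step 4

Assumption: the target SMILES defines no stereocentre and no axis, so the two hindered aryl–azulene axes are left undefined. All chiral intermediates are racemic and drawn as one enantiomer. "Guaiazulen-3-yl" means 5-isopropyl-3,8-dimethylazulen-1-yl.

Step 1
Reactants: 1 4,6-dimethylcoumarin
Product: 2 rac-4,6-dimethylchroman-2-one
Conditions: H2 (5 bar), 10% Pd/C, AcOH, 50 °C
Reagents that add atoms: none
Why: Heterogeneous catalytic hydrogenation should saturate the conjugated C3=C4 bond of the coumarin and leave lactone and arene intact; the new C4 stereocentre is formed without control, so the product is racemic.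

Step 2
Reactants: 2 rac-4,6-dimethylchroman-2-one
Product: 3 rac-4-hydroxy-3,7-dimethylindan-1-one
Conditions: AlCl3 (3 equiv), NaCl, neat melt, 180 °C; then ice, aq. HCl
Reagents that add atoms: none
Why: Fries-type rearrangement, the established dihydrocoumarin to 4-hydroxyindan-1-one conversion: AlCl3 opens the aryl ester and the acyl group attacks the only ring carbon that can close a five-membered ring (C5 of the chromanone, next to the C6 methyl), so the regiochemistry is fixed and the stereocentre is untouched.

Step 3
Reactants: 3 rac-4-hydroxy-3,7-dimethylindan-1-one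
Product: 4 7-hydroxy-3,7-dimethyl-2,3-dihydro-1H-indene-1,4(7H)-dione (racemic, both C7 epimers)
Conditions: PhI(OAc)2 (1.1 equiv), MeCN/H2O (3:1), 0 °C
Reagents that add atoms: water, O
Why: Oxidative dearomatisation of a para-alkyl phenol by the trivalent iodine reagent, with water captured at the methyl-bearing para carbon C7, should give the p-quinol; the new C7 centre is not controlled and need not be, because step 4 destroys it.

Step 4
Reactants: 4 7-hydroxy-3,7-dimethyl-2,3-dihydro-1H-indene-1,4(7H)-dione; 5 guaiazulene
Product: 7 rac-6-(guaiazulen-3-yl)-4-hydroxy-3,7-dimethylindan-1-one, via Michael adduct 6 (not isolated)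
Conditions: 5 (1.1 equiv), TsOH·H2O (10 mol %), MeCN, 20 → 50 °C
Reagents that add atoms: none
Why: Proposed new method: protonation of the C4 carbonyl lets the nucleophilic C3 of guaiazulene attack C6, the β-carbon of the C4–C5=C6 enone, and the azulenium ion loses its proton to give adduct 6; acid then removes the C7 hydroxyl as water together with the C6 hydrogen, and the dienone enolises to the C4 phenol. The closest known reaction type is the acid-catalysed Michael addition of indoles and related π-nucleophiles to p-quinols with dehydrative rearomatisation to meta-arylated phenols, alongside the known conjugate addition of guaiazulene to quinones; an azulene in this tandem process is the extension. No ring is closed, and the transient stereocentres at C6 and C7 vanish on aromatisation, leaving only the racemic C3 centre. The step needs site selectivity between the two enone β-carbons and 1,4- over 1,2-addition: C7a is a fully substituted ring-fusion carbon whereas C6 bears hydrogen, and on the azulene only C3 is free because C1 carries a methyl group. Electrophilic substitution of the phenol could never reach C6, which is meta to oxygen, so the quinol supplies the inverted polarity at exactly this carbon.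

Step 5
Reactants: 7 rac-6-(guaiazulen-3-yl)-4-hydroxy-3,7-dimethylindan-1-one
Product: 8 rac-6-(guaiazulen-3-yl)-3,7-dimethyl-1-oxoindan-4-yl trifluoromethanesulfonate
Conditions: PhNTf2 (1.2 equiv), K2CO3 (2 equiv), DMF, 0 °C → rt
Reagents that add atoms: N-phenylbis(trifluoromethanesulfonimide), O=S(=O)(N(c1ccccc1)S(=O)(=O)C(F)(F)F)C(F)(F)F
Why: O-Sulfonylation of the phenoxide (aryl triflate formation) with the mild triflyl donor PhNTf2, chosen over Tf2O so that the electron-rich azulene is not attacked.

Step 6
Reactants: 8 rac-6-(guaiazulen-3-yl)-3,7-dimethyl-1-oxoindan-4-yl trifluoromethanesulfonate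
Product: 10 rac-6-(guaiazulen-3-yl)-2-hydroxy-3,7-dimethyl-1-oxoindan-4-yl trifluoromethanesulfonate, via potassium enolate 9 (not isolated)
Conditions: KN(SiMe3)2 (1.05 equiv), THF, −78 °C; then 2-(phenylsulfonyl)-3-phenyloxaziridine (1.3 equiv), −78 °C; aq. NH4Cl
Reagents that add atoms: 2-(phenylsulfonyl)-3-phenyloxaziridine, O=S(=O)(N1OC1c1ccccc1)c1ccccc1
Why: Davis enolate hydroxylation: C2 is the only enolisable position, the ketone is far more acidic than the azulene C4-methyl, and the anionic enolate rather than the neutral azulene takes the electrophilic oxygen, which should arrive anti to the C3 methyl (trans product, a centre that step 7 removes).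

Step 7
Reactants: 10 rac-6-(guaiazulen-3-yl)-2-hydroxy-3,7-dimethyl-1-oxoindan-4-yl trifluoromethanesulfonate
Product: 11 rac-6-(guaiazulen-3-yl)-3,7-dimethyl-1,2-dioxoindan-4-yl trifluoromethanesulfonate
Conditions: Dess–Martin periodinane (1.3 equiv), pyridine, CH2Cl2, 0 °C → rt
Reagents that add atoms: none
Why: Dess–Martin oxidation of the α-hydroxy ketone to the 1,2-dione under buffered conditions that the aryl triflate and the azulene should tolerate.

Step 8
Reactants: 11 rac-6-(guaiazulen-3-yl)-3,7-dimethyl-1,2-dioxoindan-4-yl trifluoromethanesulfonate; 5 guaiazulene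
Product: 13 2,6-bis(guaiazulen-3-yl)-3,7-dimethyl-1-oxo-1H-inden-4-yl trifluoromethanesulfonate, via C2 carbinol 12 (not isolated)
Conditions: 5 (1.0 equiv), TsOH·H2O (20 mol %), ClCH2CH2Cl, rt → 60 °C
Reagents that add atoms: none
Why: Acid-catalysed Friedel–Crafts hydroxyalkylation of guaiazulene C3 by the more electrophilic, non-aryl C2 carbonyl (C1 is an aryl ketone shielded by the C7 methyl) should give carbinol 12, whose azulene-stabilised C2 cation loses the C3 proton (E1 dehydration) to form the conjugated indenone, while one equivalent of guaiazulene limits double addition.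

Step 9
Reactants: 13 2,6-bis(guaiazulen-3-yl)-3,7-dimethyl-1-oxo-1H-inden-4-yl trifluoromethanesulfonate; 14 isopropenylboronic acid pinacol ester
Product: 15 2,6-bis(guaiazulen-3-yl)-4-isopropenyl-3,7-dimethyl-1H-inden-1-one
Conditions: 14 (1.5 equiv), Pd(dppf)Cl2 (5 mol %), K3PO4 (3 equiv), 1,4-dioxane/H2O (10:1), 80 °C
Reagents that add atoms: none
Why: Suzuki–Miyaura coupling of the aryl triflate with the alkenyl boronate through zerovalent palladium formed from Pd(dppf)Cl2, with a mild phosphate base that should spare the indenone.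

Step 10
Reactants: 15 2,6-bis(guaiazulen-3-yl)-4-isopropenyl-3,7-dimethyl-1H-inden-1-one
Product: 17 2,6-bis(guaiazulen-3-yl)-4-(2-hydroxypropan-2-yl)-3,7-dimethyl-1H-inden-1-one, via silyl peroxide 16 (not isolated)
Conditions: Co(acac)2 (20 mol %), PhSiH3 (2.5 equiv), O2 (1 atm), THF/i-PrOH, 0 °C → rt
Reagents that add atoms: dioxygen, O=O
Why: Mukaiyama hydration: hydrogen-atom transfer from a cobalt hydride to the 1,1-disubstituted styrene-type alkene gives the tertiary benzylic radical, which O2 traps and the silane reduces through peroxide 16 to the Markovnikov alcohol, while the tetrasubstituted electron-poor indenone alkene should react far more slowly.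

Compound list
1 | 4,6-dimethylcoumarin | Cc1ccc2oc(=O)cc(C)c2c1 | starting material
2 | rac-4,6-dimethylchroman-2-one (one enantiomer drawn) | C[C@H]1CC(=O)Oc2ccc(C)cc21 | intermediate
3 | rac-4-hydroxy-3,7-dimethylindan-1-one (one enantiomer drawn) | C[C@H]1CC(=O)c2c(C)ccc(O)c21 | intermediate
4 | 7-hydroxy-3,7-dimethyl-2,3-dihydro-1H-indene-1,4(7H)-dione, racemic, both C7 epimers formed and used (one epimer drawn) | C[C@H]1CC(=O)C2=C1C(=O)C=C[C@@]2(C)O | intermediate
5 | guaiazulene (7-isopropyl-1,4-dimethylazulene) | c1cc(C)c2cc(C(C)C)ccc(C)c1-2 | starting material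
6 | 6-(guaiazulen-3-yl)-7-hydroxy-3,7-dimethyl-2,3,6,7-tetrahydro-1H-indene-1,4(5H)-dione, diastereomer mixture at C6 and C7, not isolated | C[C@H]1CC(=O)C2=C1C(=O)CC(c1cc(C)c3cc(C(C)C)ccc(C)c1-3)C2(C)O | intermediate
7 | rac-6-(guaiazulen-3-yl)-4-hydroxy-3,7-dimethylindan-1-one | C[C@H]1CC(=O)c2c(C)c(-c3cc(C)c4cc(C(C)C)ccc(C)c3-4)cc(O)c21 | intermediate
8 | rac-6-(guaiazulen-3-yl)-3,7-dimethyl-1-oxoindan-4-yl trifluoromethanesulfonate | C[C@H]1CC(=O)c2c(C)c(-c3cc(C)c4cc(C(C)C)ccc(C)c3-4)cc(OS(=O)(=O)C(F)(F)F)c21 | intermediate
9 | potassium enolate of 8 (potassium 1H-inden-3-olate), not isolated | C[C@H]1C=C([O-])c2c(C)c(-c3cc(C)c4cc(C(C)C)ccc(C)c3-4)cc(OS(=O)(=O)C(F)(F)F)c21.[K+] | intermediate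
10 | rac-6-(guaiazulen-3-yl)-2-hydroxy-3,7-dimethyl-1-oxoindan-4-yl trifluoromethanesulfonate (trans isomer expected and drawn; cis isomer equally usable) | C[C@H]1[C@H](O)C(=O)c2c(C)c(-c3cc(C)c4cc(C(C)C)ccc(C)c3-4)cc(OS(=O)(=O)C(F)(F)F)c21 | intermediate
11 | rac-6-(guaiazulen-3-yl)-3,7-dimethyl-1,2-dioxoindan-4-yl trifluoromethanesulfonate | C[C@H]1C(=O)C(=O)c2c(C)c(-c3cc(C)c4cc(C(C)C)ccc(C)c3-4)cc(OS(=O)(=O)C(F)(F)F)c21 | intermediate
12 | 2,6-bis(guaiazulen-3-yl)-2-hydroxy-3,7-dimethyl-1-oxoindan-4-yl trifluoromethanesulfonate, racemic, azulenyl expected trans to the C3 methyl, not isolated | C[C@H]1[C@](O)(c5cc(C)c6cc(C(C)C)ccc(C)c5-6)C(=O)c2c(C)c(-c3cc(C)c4cc(C(C)C)ccc(C)c3-4)cc(OS(=O)(=O)C(F)(F)F)c21 | intermediate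
13 | 2,6-bis(guaiazulen-3-yl)-3,7-dimethyl-1-oxo-1H-inden-4-yl trifluoromethanesulfonate | CC1=C(c5cc(C)c6cc(C(C)C)ccc(C)c5-6)C(=O)c2c(C)c(-c3cc(C)c4cc(C(C)C)ccc(C)c3-4)cc(OS(=O)(=O)C(F)(F)F)c21 | intermediate
14 | isopropenylboronic acid pinacol ester | CC(=C)B1OC(C)(C)C(C)(C)O1 | starting material
15 | 2,6-bis(guaiazulen-3-yl)-4-isopropenyl-3,7-dimethyl-1H-inden-1-one | CC1=C(c5cc(C)c6cc(C(C)C)ccc(C)c5-6)C(=O)c2c(C)c(-c3cc(C)c4cc(C(C)C)ccc(C)c3-4)cc(C(C)=C)c21 | intermediate
16 | phenylsilyl peroxide of the target carbinol (2-aryl-2-propyl phenylsilyl peroxide), not isolated | CC1=C(c5cc(C)c6cc(C(C)C)ccc(C)c5-6)C(=O)c2c(C)c(-c3cc(C)c4cc(C(C)C)ccc(C)c3-4)cc(C(C)(C)OO[SiH2]c7ccccc7)c21 | intermediate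
17 | 2,6-bis(guaiazulen-3-yl)-4-(2-hydroxypropan-2-yl)-3,7-dimethyl-1H-inden-1-one (CNP0151235.0) | CC1=C(c2cc(C)c3cc(C(C)C)ccc(C)c2-3)C(=O)c2c(C)c(-c3cc(C)c4cc(C(C)C)ccc(C)c3-4)cc(C(C)(C)O)c21 | target

Total step count: 10. Longest linear sequence: 10 steps, from 1 to 17.

Steps most likely to fail

1. Step 4 (Proposed new method). Acid may consume the quinol before the C–C bond forms. Possible paths are γ-enolisation at C3 with loss of the C7 hydroxyl (an internal redox to an indenone phenol), a dienone–phenol methyl shift, or ionisation toward a quinone methide. Attack at C6 is also slowed by the adjacent quaternary C7 and the peri methyl of the azulene. The fallback uses known chemistry, sets out from 4 and returns at 7. 48% aq. HBr in AcOH at room temperature should add bromide to C6 and dehydrate, as hydrogen halides do with p-quinols, to give 6-bromo-4-hydroxy-3,7-dimethylindan-1-one F1. Palladium-catalysed direct C3–H arylation of guaiazulene 5 with F1 (Pd(OAc)2, KOAc, DMAc, 120 °C), a known coupling mode of guaiazulene with aryl bromides, should then give 7.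

2. Step 10. Peroxyl or carbon radicals may add to the two azulene units, or hydrogen-atom transfer may reduce the indenone C2=C3 bond, instead of clean Markovnikov hydration. The fallback is ionic, sets out from 15 and returns at 17. HCl (4 M in dioxane) in CH2Cl2 at −20 °C should add in the Markovnikov sense to give 2,6-bis(guaiazulen-3-yl)-4-(2-chloropropan-2-yl)-3,7-dimethyl-1H-inden-1-one F2; the azulenes are only protonated reversibly. SN1 hydrolysis of F2 in acetone/H2O with NaHCO3 at room temperature should then give 17, and any alkene re-formed by elimination can be recycled.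

3. Step 3. Water may attack an ortho carbon, or the phenol may couple oxidatively, because the acyl group next to C7 disfavours positive charge at the para carbon. The fallback sets out from 3 and returns at 4. Singlet oxygen generated from KHSO5 (as Oxone, 2KHSO5·KHSO4·K2SO4) and NaHCO3 in MeCN/H2O should add to the para carbon of the phenolate and give 7-hydroperoxy-3,7-dimethyl-2,3-dihydro-1H-indene-1,4(7H)-dione F3. Reduction of F3 with Me2S should give 4.

Further compounds
F1 | step 4 | rac-6-bromo-4-hydroxy-3,7-dimethylindan-1-one | C[C@H]1CC(=O)c2c(C)c(Br)cc(O)c21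
F2 | step 10 | 2,6-bis(guaiazulen-3-yl)-4-(2-chloropropan-2-yl)-3,7-dimethyl-1H-inden-1-one | CC1=C(c5cc(C)c6cc(C(C)C)ccc(C)c5-6)C(=O)c2c(C)c(-c3cc(C)c4cc(C(C)C)ccc(C)c3-4)cc(C(C)(C)Cl)c21
F3 | step 3 | 7-hydroperoxy-3,7-dimethyl-2,3-dihydro-1H-indene-1,4(7H)-dione (racemic, both C7 epimers) | C[C@H]1CC(=O)C2=C1C(=O)C=CC2(C)OO
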